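The pitfall in this flask is to book every part of solid substrate that dissolves as target, when dissolved substrate also attacks the target already made.

solid substrate 10 mM; gas 1.3 mM (held); time 8.0 h

    2 reagent → self-condensation product (k1 = 0.41 M⁻¹ s⁻¹)
    dissolved substrate + reagent → target (k2 = 0.62 M⁻¹ s⁻¹)
    solid substrate ⇌ dissolved substrate, rate k3*(cs3 - [dissolved substrate]) while solid is left; crystals form when [dissolved substrate] > cs3 (cs3 = 0.64 mM, k3 = 6.2 × 10⁻⁴ s⁻¹)
    gas ⇌ reagent, rate k4*(csat - [reagent]) (k4 = 0.0016 s⁻¹, csat = 1.3 mM)
    dissolved substrate + target → side product (k5 = 0.17 M⁻¹ s⁻¹)

- in percentages every species weighs as the solid substrate in it: one side product counts as two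
- two of one species on the left: rate k times its square, two consumed each time
- as a solid, counted per litre of solution: solid substrate
- at the start none of reagent is dissolved
- at the start none of the solid substrate is in solution
- dissolved substrate means what is dissolved; the solid is not counted in it
- run time (flask): 8.0 h

- target at 8.0 h, in percent of the solid substrate charged
- concentration of dissolved substrate in solution at 2.0 h, in percent of saturation
- the change that raises the amount of target at 8.0 h, in percent of the solid substrate charged most ("none" if none brings more than 2 percentage points) (Tuesday's / Sunday's / Thursday's / Wednesday's / none)
- amount of target at 8.0 h, in percent of the solid substrate charged, after Tuesday's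

- Tuesday's: doubling the dissolution coefficient of step 3, all else as stated
- Sunday's: doubling the transfer coefficient of step 4, all else as stated
- Thursday's: doubling the saturation concentration of gas, all else as stated
- Wednesday's: doubling the solubility in step 3, all else as stated

I begin with reagent. Transfer from the gas and self-condensation balance at a plateau:

reagent plateau = 0.892 mM

Even at saturation, dissolved substrate takes less reagent than self-condensation does, so I hold reagent there, and the passing into target becomes pseudo-first-order in dissolved substrate. Target then climbs towards the level at which its loss to dissolved substrate equals its making:

ceiling share = 32.5 %

This is the ceiling share, the fraction of the charge at which dissolved substrate destroys target as fast as it makes it. With target at half that ceiling, dissolution balances the losses of dissolved substrate: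

dissolved share = 2.74 %

First way, by the clock: with the dissolved share held, target closes on the ceiling exponentially and reaches 73.8 % of it by 8.0 h, which gives

y = 24.0 %

Second way, by the book: dissolution feeds 65.4 % of the charge, under the whole charge. Reaching that point on the ceiling spends 63.2 %, and 2.74 % stands in solution. The feed, reckoned from dissolution, and the spending, reckoned from the two reactions, meet, but both lean on the same reagent plateau, so this tests the dissolved share and not the plateau.

Dissolution against the passing into target gives a bound of 52.9 % of saturation for dissolved substrate at 2.0 h, and the loss to target comes on top. Doubling the saturation concentration moves the plateau to 1.48 mM, above the 1.03 mM from doubling transfer. The clock ranks Thursday's first, and Tuesday's gives 27.6 %.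

The forecast gives 37 %, 47 %, Wednesday's and 49 %, reasoning that “Doubling the solubility lifts dissolved substrate more than doubling the dissolution coefficient does”. Its target stands above mine.

The simulation gives 23.0 %, 48.5 %, Thursday's with a gain of 11 percentage points, and 25.5 %.

In this flask target has reached 70.8 % of the ceiling share. The neighbour flask holds 40 mM of solid substrate, which brings its ceiling share down to 8.13 %. The same clock fraction then gives 6.00 % of its charge as target. That neighbour flask gives 5.74 %, with 84.0 % of its charge still solid.

Its constants were set for the occasion; the flask was simulated.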